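Everything rests on cutting ring B (C1, C2, C6, C7, C8, C9) into three achiral pieces. The cut exploits two features: ring B carries one exocyclic carbon, C10 on C1, and a vicinal branched pair, C6 (bearing C5) and C7 (bearing isopropyl). A β-silyloxy aldehyde supplies C2, C6 and C5, a nitroalkene C7 and C8, acrolein C9, C1 and C10. One amine-catalysed Michael/Michael/aldol-condensation cascade forms C6–C7, C8–C9 and C1=C2, closes ring B and sets C6 and C7. Nitro marks C8 for oxygen; the enal sets up a Claisen shift for C2–C3 and the methylene. Ring A is closed last through C4–C5.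

Key step: step 3

Remark: atom labels are C10=C1, ring fusion C2 and C6, C3, ketone C4, acetoxy C5, isopropyl C7, hydroxy C8, angeloyloxy C9. β is the ring face that carries the C7 isopropyl group and α is the opposite face. TBS = tert-butyldimethylsilyl. In the target the ring fusion is trans (H2 α, H6 β). C5–OAc is β. C8–OH (β) and C9–OAng (α) are trans-diaxial on ring B. The target is (2R,5R,6R,7S,8S,9S).

Step 1
Reactants: 1 isobutyraldehyde; 2 nitromethane
Product: 3 3-methyl-1-nitrobutan-2-ol (racemic)
Conditions: KOt-Bu (10 mol %), THF/t-BuOH, 0 °C to rt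
Reagents that add atoms: none
Why: The base-catalysed Henry reaction of nitromethane with an aliphatic aldehyde is reliable, and the configuration of the new carbinol does not matter because step 2 removes it.

Step 2
Reactants: 3 3-methyl-1-nitrobutan-2-ol
Product: 5 (E)-3-methyl-1-nitrobut-1-ene, via nitro mesylate 4 (not isolated)
Conditions: MsCl, Et3N, CH2Cl2, 0 °C
Reagents that add atoms: none
Why: Mesylation followed by E1cB elimination through the acidic α-nitro proton gives the conjugated nitroalkene, and the E isomer is favoured because it keeps the isopropyl and nitro groups apart.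

Step 3
Reactants: 6 3-[(tert-butyldimethylsilyl)oxy]propanal; 5 (E)-3-methyl-1-nitrobut-1-ene; 7 acrolein
Product: 10 (3R,4S,5S)-3-{[(tert-butyldimethylsilyl)oxy]methyl}-5-nitro-4-(propan-2-yl)cyclohex-1-ene-1-carbaldehyde, via syn nitro aldehyde 8 (not isolated), via nitro dialdehyde 9 (not isolated)
Conditions: (R)-2-[diphenyl(trimethylsilyloxy)methyl]pyrrolidine (20 mol %), PhCO2H (20 mol %), toluene, 0 °C; 7 added slowly once 5 is consumed, 0 °C to rt
Reagents that add atoms: none
Why: The catalyst condenses with 6 to an E-enamine that adds to 5 (C6–C7) to give 8, the nitronate of 8 adds to the iminium ion of acrolein (C8–C9) to give 9, and the C1 enamine of 9 attacks the C2 aldehyde and loses water (C1=C2). This is the known secondary-amine-catalysed Michael/Michael/aldol-condensation triple cascade of an aldehyde, a nitroalkene and an enal, applied here to an aliphatic nitroalkene and the parent enal. Ring B closes by a 6-(enolexo)-exo-trig aldol addition followed by dehydration. C6 and C7 are set together in the first Michael step by the enamine face left open by the diphenyl(silyloxy)methyl group, so the R catalyst should give the (6R,7S) syn adduct, which becomes the trans C5/isopropyl pair of ring B; C8 is epimerisable, settles with nitro equatorial and is erased in step 6. The step needs chemoselectivity among three partners: only 6 can form a nucleophilic enamine, the nitroalkene is its best acceptor, and acrolein is held back until 5 is gone so that it meets only the nitronate. The silyl ether matches the silyloxymethyl aldehydes already inside the scope of this cascade, and the weakly acidic medium limits β-elimination from 6 and 8.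

Step 4
Reactants: 10 cyclohexenecarbaldehyde from step 3
Product: 11 [(3R,4S,5S)-3-{[(tert-butyldimethylsilyl)oxy]methyl}-5-nitro-4-(propan-2-yl)cyclohex-1-en-1-yl]methanol
Conditions: NaBH4, MeOH/CH2Cl2, 0 °C
Reagents that add atoms: none
Why: The 1,2-reduction of the enal by borohydride is much faster than any reaction at the nitro group or the silyl ether, and it creates no stereocentre.

Step 5
Reactants: 11 allylic alcohol
Product: 13 ethyl 2-[(1R,2R,3S,4S)-2-{[(tert-butyldimethylsilyl)oxy]methyl}-6-methylidene-4-nitro-3-(propan-2-yl)cyclohexyl]acetate, via ketene acetal 12 (not isolated)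
Conditions: MeC(OEt)3 (excess), EtCO2H (10 mol %), 135 °C, EtOH distilled off
Reagents that add atoms: triethyl orthoacetate, CC(OCC)(OCC)OCC
Why: In this Johnson–Claisen rearrangement the [3,3] shift of 12 forms C2–C3 and moves the alkene to C1=C10, and the bond should form on the β face of C2 (equatorial trajectory) because the α face carries the C6 CH2OTBS group, pushed forward by the isopropyl group, and the axial hydrogens at C7 and C9, so the C3–C4 arm ends trans to C5.

Step 6
Reactants: 13 nitro ester
Product: 15 ethyl 2-[(1R,2R,3S)-2-{[(tert-butyldimethylsilyl)oxy]methyl}-6-methylidene-4-oxo-3-(propan-2-yl)cyclohexyl]acetate, via sodium nitronate 14 (not isolated)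
Conditions: NaOEt, EtOH, 0 °C; then added to TiCl3, NH4OAc, H2O/THF, pH 5–6, 0 °C to rt; crude product used at once
Reagents that add atoms: water, O
Why: In this reductive Nef reaction trivalent titanium cleaves the N–O bonds of 14 and the imine hydrolyses in a buffered medium that spares the ester, the silyl ether and the β,γ-placed methylene, while C7 keeps its more stable equatorial isopropyl group and immediate use of 15 forestalls alkene migration into conjugation.

Step 7
Reactants: 15 keto ester
Product: 17 (1R,2S,3R,4R)-3-{[(tert-butyldimethylsilyl)oxy]methyl}-4-(2-hydroxyethyl)-5-methylidene-2-(propan-2-yl)cyclohexan-1-ol, via hydroxy ester 16 (not isolated)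
Conditions: LiBH(s-Bu)3, THF, −78 °C; then LiAlH4, −78 to 0 °C; NaOH, H2O2 work-up
Reagents that add atoms: none
Why: The bulky borohydride attacks the 2-isopropylcyclohexanone from the equatorial α side, as in the menthone-to-neomenthol reduction, and so sets the axial β-hydroxyl at C8 cis to isopropyl before any group at C9 can block that side, after which LiAlH4 reduces the ester to the C4 alcohol in the same flask.

Step 8
Reactants: 17 diol
Product: 18 (1R,2S,3R,4R)-1-[(TBS)oxy]-4-{2-[(TBS)oxy]ethyl}-3-{[(TBS)oxy]methyl}-5-methylidene-2-(propan-2-yl)cyclohexane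
Conditions: TBSOTf, 2,6-lutidine, CH2Cl2, 0 °C to rt
Reagents that add atoms: tert-butyldimethylsilyl triflate, CC(C)(C)[Si](C)(C)OS(=O)(=O)C(F)(F)F
Why: A silyl triflate with a hindered pyridine base silylates the primary C4 hydroxyl and the hindered axial C8 hydroxyl in one operation, giving three ethers of one kind that differ strongly in steric shielding.

Step 9
Reactants: 18 tris-silyl ether
Product: 19 (1S,2S,3S,4R,5R)-2-[(TBS)oxy]-5-{2-[(TBS)oxy]ethyl}-4-{[(TBS)oxy]methyl}-6-methylidene-3-(propan-2-yl)cyclohexan-1-ol (C9 α-alcohol)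
Conditions: SeO2 (30 mol %), t-BuOOH, CH2Cl2, 0 °C to rt
Reagents that add atoms: selenium dioxide (oxygen donor), O=[Se]=O; tert-butyl hydroperoxide (restores SeO2), CC(C)(C)OO
Why: Allylic hydroxylation with SeO2 (ene reaction, then [2,3]-sigmatropic shift) takes the C9 methylene in preference to the tertiary C2–H and returns the alkene to C1=C10, and oxygen arrives along the axial α trajectory anti to the axial C8 silyloxy group, which sets the trans-diaxial C8/C9 pattern.

Step 10
Reactants: 19 C9 α-alcohol; 20 angelic acid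
Product: 22 (1S,2S,3S,4R,5R)-2-[(TBS)oxy]-5-{2-[(TBS)oxy]ethyl}-4-{[(TBS)oxy]methyl}-6-methylidene-3-(propan-2-yl)cyclohexyl (2Z)-2-methylbut-2-enoate, via mixed anhydride 21 (not isolated)
Conditions: 20, 2,4,6-Cl3C6H2COCl, Et3N, toluene, rt; then 19, 80 °C
Reagents that add atoms: none
Why: Esterification through the 2,4,6-trichlorobenzoyl mixed anhydride (Yamaguchi-type activation) without a nucleophilic catalyst acylates the only free hydroxyl with retention at C9 and avoids the addition–elimination path that turns an angelate into a tiglate.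

Step 11
Reactants: 22 angelate
Product: 23 (1S,2S,3S,4R,5R)-2-[(TBS)oxy]-5-(2-hydroxyethyl)-4-(hydroxymethyl)-6-methylidene-3-(propan-2-yl)cyclohexyl (2Z)-2-methylbut-2-enoate
Conditions: HF·pyridine, pyridine, THF, 0 °C
Reagents that add atoms: none
Why: Buffered fluoride desilylation discriminates on steric grounds, so the two primary ethers at C4 and C5 are cleaved while the axial secondary ether at C8, flanked by the isopropyl group and the angelate, stays.

Step 12
Reactants: 23 diol
Product: 24 (1S,2S,3S,4R,5R)-2-[(TBS)oxy]-4-formyl-6-methylidene-5-(2-oxoethyl)-3-(propan-2-yl)cyclohexyl (2Z)-2-methylbut-2-enoate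
Conditions: (COCl)2, DMSO, CH2Cl2, −78 °C; then Et3N, −78 to 0 °C
Reagents that add atoms: none
Why: The Swern oxidation activates both hydroxyls before base is added, so the dialdehyde forms without a lactol that could be oxidised on to a lactone, and the formyl group at C6 is already in its more stable equatorial position.

Step 13
Reactants: 24 dialdehyde
Product: 25 (1R,3aR,5S,6S,7S,7aR)-6-[(TBS)oxy]-1-hydroxy-4-methylidene-2-oxo-7-(propan-2-yl)octahydro-1H-inden-5-yl (2Z)-2-methylbut-2-enoate
Conditions: 2-(pentafluorophenyl)-6,7-dihydro-5H-pyrrolo[2,1-c][1,2,4]triazol-2-ium tetrafluoroborate (10 mol %), i-Pr2NEt (20 mol %), CH2Cl2 (0.02 M), rt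
Reagents that add atoms: none
Why: In this carbene-catalysed intramolecular crossed benzoin reaction the carbene converts the unhindered C4 aldehyde into the acyl-anion equivalent and the α-branched C5 aldehyde acts as acceptor (5-exo-trig closure of ring A on two trans-diequatorial arms), which puts the ketone at C4 and the carbinol at C5, with the hydroxyl in the pseudo-equatorial β position away from the α-axial hydrogens at C2 and C7.

Step 14
Reactants: 25 ketol
Product: 26 (1R,3aR,5S,6S,7S,7aR)-1-acetoxy-6-[(TBS)oxy]-4-methylidene-2-oxo-7-(propan-2-yl)octahydro-1H-inden-5-yl (2Z)-2-methylbut-2-enoate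
Conditions: Ac2O, pyridine, DMAP (cat.), CH2Cl2, 0 °C
Reagents that add atoms: acetic anhydride, CC(=O)OC(C)=O
Why: This is a standard acylation of the only free hydroxyl, and the mild base and low temperature avoid enolisation of the ketol, so C5 is retained.

Step 15
Reactants: 26 silyl ether
Product: 27 target, (1R,3aR,5S,6S,7S,7aR)-1-acetoxy-6-hydroxy-4-methylidene-2-oxo-7-(propan-2-yl)octahydro-1H-inden-5-yl (2Z)-2-methylbut-2-enoate
Conditions: HF (48 % aq.), MeCN, 0 °C to rt
Reagents that add atoms: none
Why: Acidic fluoride cleaves the last silyl ether without touching the acetate, the angelate or the methylene group, and the trans-diaxial arrangement of C8–OH and C9–OAng rules out acyl migration.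

Compound list
1 | isobutyraldehyde | CC(C)C=O | starting material
2 | nitromethane | C[N+](=O)[O-] | starting material
3 | 3-methyl-1-nitrobutan-2-ol (racemic) | CC(C)C(O)C[N+](=O)[O-] | intermediate
4 | 3-methyl-1-nitrobutan-2-yl methanesulfonate | CC(C)C(OS(C)(=O)=O)C[N+](=O)[O-] | intermediate
5 | (E)-3-methyl-1-nitrobut-1-ene | CC(C)/C=C/[N+](=O)[O-] | intermediate
6 | 3-[(tert-butyldimethylsilyl)oxy]propanal | O=CCCO[Si](C)(C)C(C)(C)C | starting material
7 | acrolein | C=CC=O | starting material
8 | (2R,3S)-2-{[(TBS)oxy]methyl}-4-methyl-3-(nitromethyl)pentanal (syn) | O=C[C@@H](CO[Si](C)(C)C(C)(C)C)[C@H](C(C)C)C[N+](=O)[O-] | intermediate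
9 | (2R,3S,4S)-2-{[(TBS)oxy]methyl}-4-nitro-3-(propan-2-yl)heptanedial | O=C[C@@H](CO[Si](C)(C)C(C)(C)C)[C@H](C(C)C)[C@@H]([N+](=O)[O-])CCC=O | intermediate
10 | (3R,4S,5S)-3-{[(TBS)oxy]methyl}-5-nitro-4-(propan-2-yl)cyclohex-1-ene-1-carbaldehyde | O=CC1=C[C@@H](CO[Si](C)(C)C(C)(C)C)[C@H](C(C)C)[C@@H]([N+](=O)[O-])C1 | intermediate
11 | [(3R,4S,5S)-3-{[(TBS)oxy]methyl}-5-nitro-4-(propan-2-yl)cyclohex-1-en-1-yl]methanol | OCC1=C[C@@H](CO[Si](C)(C)C(C)(C)C)[C@H](C(C)C)[C@@H]([N+](=O)[O-])C1 | intermediate
12 | 1-ethoxyvinyl ether of 11 (ketene acetal) | C=C(OCC)OCC1=C[C@@H](CO[Si](C)(C)C(C)(C)C)[C@H](C(C)C)[C@@H]([N+](=O)[O-])C1 | intermediate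
13 | ethyl 2-[(1R,2R,3S,4S)-2-{[(TBS)oxy]methyl}-6-methylidene-4-nitro-3-(propan-2-yl)cyclohexyl]acetate | C=C1[C@H](CC(=O)OCC)[C@@H](CO[Si](C)(C)C(C)(C)C)[C@H](C(C)C)[C@@H]([N+](=O)[O-])C1 | intermediate
14 | sodium nitronate of 13 | C=C1[C@H](CC(=O)OCC)[C@@H](CO[Si](C)(C)C(C)(C)C)[C@H](C(C)C)C(=[N+]([O-])[O-])C1.[Na+] | intermediate
15 | ethyl 2-[(1R,2R,3S)-2-{[(TBS)oxy]methyl}-6-methylidene-4-oxo-3-(propan-2-yl)cyclohexyl]acetate | C=C1[C@H](CC(=O)OCC)[C@@H](CO[Si](C)(C)C(C)(C)C)[C@H](C(C)C)C(=O)C1 | intermediate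
16 | ethyl 2-[(1R,2R,3S,4R)-2-{[(TBS)oxy]methyl}-4-hydroxy-6-methylidene-3-(propan-2-yl)cyclohexyl]acetate | C=C1[C@H](CC(=O)OCC)[C@@H](CO[Si](C)(C)C(C)(C)C)[C@H](C(C)C)[C@H](O)C1 | intermediate
17 | (1R,2S,3R,4R)-3-{[(TBS)oxy]methyl}-4-(2-hydroxyethyl)-5-methylidene-2-(propan-2-yl)cyclohexan-1-ol | C=C1[C@H](CCO)[C@@H](CO[Si](C)(C)C(C)(C)C)[C@H](C(C)C)[C@H](O)C1 | intermediate
18 | tris-TBS ether of the C4, C5, C8 triol (C8–OTBS β, axial) | C=C1[C@H](CCO[Si](C)(C)C(C)(C)C)[C@@H](CO[Si](C)(C)C(C)(C)C)[C@H](C(C)C)[C@H](O[Si](C)(C)C(C)(C)C)C1 | intermediate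
19 | C9 α-alcohol of 18 (C8–OTBS and C9–OH trans-diaxial) | C=C1[C@H](CCO[Si](C)(C)C(C)(C)C)[C@@H](CO[Si](C)(C)C(C)(C)C)[C@H](C(C)C)[C@H](O[Si](C)(C)C(C)(C)C)[C@H]1O | intermediate
20 | angelic acid, (Z)-2-methylbut-2-enoic acid | C/C=C(/C)C(=O)O | starting material
21 | angelic 2,4,6-trichlorobenzoic anhydride | C/C=C(/C)C(=O)OC(=O)c1c(Cl)cc(Cl)cc1Cl | intermediate
22 | C9 angelate of 19 | C=C1[C@H](CCO[Si](C)(C)C(C)(C)C)[C@@H](CO[Si](C)(C)C(C)(C)C)[C@H](C(C)C)[C@H](O[Si](C)(C)C(C)(C)C)[C@H]1OC(=O)/C(C)=C\C | intermediate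
23 | C4,C5 diol (C8–OTBS, C9–OAng) | C=C1[C@H](CCO)[C@@H](CO)[C@H](C(C)C)[C@H](O[Si](C)(C)C(C)(C)C)[C@H]1OC(=O)/C(C)=C\C | intermediate
24 | C4,C5 dialdehyde (C8–OTBS, C9–OAng) | C=C1[C@H](CC=O)[C@@H](C=O)[C@H](C(C)C)[C@H](O[Si](C)(C)C(C)(C)C)[C@H]1OC(=O)/C(C)=C\C | intermediate
25 | trans-hydrindane ketol (C4 ketone, C5 β-OH, C8–OTBS) | C=C1[C@@H]2CC(=O)[C@H](O)[C@H]2[C@H](C(C)C)[C@H](O[Si](C)(C)C(C)(C)C)[C@H]1OC(=O)/C(C)=C\C | intermediate
26 | C5 acetate of 25 | C=C1[C@@H]2CC(=O)[C@H](OC(C)=O)[C@H]2[C@H](C(C)C)[C@H](O[Si](C)(C)C(C)(C)C)[C@H]1OC(=O)/C(C)=C\C | intermediate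
27 | CNP0317011.1 | C=C1[C@@H]2CC(=O)[C@H](OC(C)=O)[C@H]2[C@H](C(C)C)[C@H](O)[C@H]1OC(=O)/C(C)=C\C | target

Total step count: 15. Longest linear sequence: 15 steps (from 1 and 2). Compounds 6, 7, 20 and both catalysts are purchased.

Steps most likely to fail

Step 3.
- What may go wrong: the first Michael addition to the aliphatic nitroalkene may be slow. Silanol may be lost by β-elimination from 6 or 8. Acrolein may oligomerise or intercept the enamine of 6.
- Fallback (sets out from 5 and 6, comes back at 11): the cascade is replaced by two separate operations with a phosphonate ring closure. The first Michael addition alone is run with the same catalyst and 8 is isolated. Cs2CO3 in CH2Cl2 at 0 °C adds its nitronate to ethyl 2-(diethoxyphosphoryl)acrylate to give the phosphonate adduct F1. After addition of EtOH this closes ring B by intramolecular Horner–Wadsworth–Emmons olefination to ethyl cyclohexenecarboxylate F2. Reduction with i-Bu2AlH (CH2Cl2, −78 °C) gives 11.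

Step 5.
- What may go wrong: facial selectivity at C2 may be poor. The torsionally favoured axial α approach may compete with the sterically favoured β approach, and a C2 epimer would then travel through steps 6 to 8.
- Fallback (sets out from 18 obtained in admixture with its C2 epimer F3, comes back at 18): kinetic face control is replaced by thermodynamic control. Ozonolysis of the mixture (O3, CH2Cl2, −78 °C; then PPh3) gives the C1 ketones, α-arm ketone F4 and β-arm ketone F5. C2 is now α to a carbonyl group. Brief treatment with DBU in toluene at rt should drain F4 into F5, whose C2 arm is equatorial and trans to C5. Wittig methylenation (Ph3PCH3Br, KN(SiMe3)2, THF, 0 °C) restores C1=C10 and returns 18.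

Step 13.
- What may go wrong: umpolung may occur at the wrong aldehyde and place the ketone at C5. Facial selectivity at C5 may be poor. The ketol may isomerise under base, or the carbene may be lost to side reactions.
- Fallback (sets out from 24, comes back at 25): the redox-neutral coupling is replaced by reductive coupling and re-oxidation. SmI2 (THF, t-BuOH, −78 °C to rt) effects pinacol cyclisation to the cis-diol F6. One equivalent of 2-iodoxybenzoic acid in DMSO oxidises 1,2-diols to ketols without C–C cleavage. It should take the unhindered C4 carbinol and leave the C5 carbinol, which is screened by C6 and the isopropyl group, giving 25.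

Further compounds
F1 | step 3 | ethyl (4S,5S,6R)-2-(diethoxyphosphoryl)-6-{[(TBS)oxy]methyl}-4-nitro-7-oxo-5-(propan-2-yl)heptanoate (mixture at C2 of the chain) | O=C[C@@H](CO[Si](C)(C)C(C)(C)C)[C@H](C(C)C)[C@@H]([N+](=O)[O-])CC(C(=O)OCC)P(=O)(OCC)OCC
F2 | step 3 | ethyl (3R,4S,5S)-3-{[(TBS)oxy]methyl}-5-nitro-4-(propan-2-yl)cyclohex-1-ene-1-carboxylate | CCOC(=O)C1=C[C@@H](CO[Si](C)(C)C(C)(C)C)[C@H](C(C)C)[C@@H]([N+](=O)[O-])C1
F3 | step 5 | C2 epimer of 18 (C3–C4 arm α, axial) | C=C1[C@@H](CCO[Si](C)(C)C(C)(C)C)[C@@H](CO[Si](C)(C)C(C)(C)C)[C@H](C(C)C)[C@H](O[Si](C)(C)C(C)(C)C)C1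
F4 | step 5 | (2S,3S,4S,5R)-5-[(TBS)oxy]-2-{2-[(TBS)oxy]ethyl}-3-{[(TBS)oxy]methyl}-4-(propan-2-yl)cyclohexan-1-one | O=C1[C@@H](CCO[Si](C)(C)C(C)(C)C)[C@@H](CO[Si](C)(C)C(C)(C)C)[C@H](C(C)C)[C@H](O[Si](C)(C)C(C)(C)C)C1
F5 | step 5 | (2R,3S,4S,5R)-5-[(TBS)oxy]-2-{2-[(TBS)oxy]ethyl}-3-{[(TBS)oxy]methyl}-4-(propan-2-yl)cyclohexan-1-one | O=C1[C@H](CCO[Si](C)(C)C(C)(C)C)[C@@H](CO[Si](C)(C)C(C)(C)C)[C@H](C(C)C)[C@H](O[Si](C)(C)C(C)(C)C)C1
F6 | step 13 | (1R,2S,3aR,5S,6S,7S,7aR)-6-[(TBS)oxy]-1,2-dihydroxy-4-methylidene-7-(propan-2-yl)octahydro-1H-inden-5-yl (2Z)-2-methylbut-2-enoate | C=C1[C@@H]2C[C@H](O)[C@H](O)[C@H]2[C@H](C(C)C)[C@H](O[Si](C)(C)C(C)(C)C)[C@H]1OC(=O)/C(C)=C\C
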